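The route rests on cutting ring B (the dihydropyranone) at O1–C8a and C4–C4a. These bonds leave adjacent carbons of ring A, with the C5 oxygen next to C4a, exactly the pattern a 3-alkoxyaryne accepts from an O-nucleophile carrying an acyl group. In one operation the alkoxide of a syn-aldol ester adds to 3,5-dimethoxybenzyne at C8a and the C4a anion closes onto the ester, so both bonds and ring B form while the base-sensitive cis C2/C3 methyl pair is delivered intact. The precursors are o-silylaryl triflate 8 and the O-trimethylsilyl methyl ester 15 of an Evans syn aldol. O5 demethylation, a Claisen–Cope prenyl shift to C8 and a quinone-methide annulation at C6 complete the acid.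

Key step: step 7

Numbering: chromanone numbering is used throughout; ring A is the benzene ring, ring B the oxygen heterocycle.
Assumption: both pseudoenantiomeric cinchona squaramides are available, so the catalyst series in step 12 can be matched to the required 3R side-chain centre.

Step 1
Reactants: 1 3,5-dimethoxyphenol
Product: 2 3,5-dimethoxyphenyl N-isopropylcarbamate
Conditions: i-PrNCO, Et3N (cat.), CH2Cl2, rt
Reagents that add atoms: isopropyl isocyanate, CC(C)N=C=O
Why: Amine-catalysed addition of the phenol to the isocyanate (carbamoylation) installs a removable N–H carbamate as ortho-directing group.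

Step 2
Reactants: 2 3,5-dimethoxyphenyl N-isopropylcarbamate
Product: 6 3,5-dimethoxy-2-(trimethylsilyl)phenyl N-isopropylcarbamate, via N-silyl carbamate 3 (not isolated), via aryllithium 4 (not isolated), via N-silyl arylsilane 5 (not isolated)
Conditions: TBSOTf, TMEDA, Et2O, 0 °C to rt; n-BuLi, TMEDA, −78 °C; TMSCl, −78 °C to rt; aq. NaHSO4
Reagents that add atoms: chlorotrimethylsilane, C[Si](C)(C)Cl
Why: Directed ortho-metalation: after N-silylation in the flask the carbamate steers lithiation to the position flanked by carbamate and methoxy (both such positions are equivalent), TMSCl traps the aryllithium, and the acidic work-up removes the N-silyl group.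

Step 3
Reactants: 6 3,5-dimethoxy-2-(trimethylsilyl)phenyl N-isopropylcarbamate
Product: 8 3,5-dimethoxy-2-(trimethylsilyl)phenyl trifluoromethanesulfonate, via silyl phenol 7 (not isolated)
Conditions: DBU, Et2NH, MeCN, 40 °C; then PhNTf2, rt
Reagents that add atoms: N-phenylbis(trifluoromethanesulfonimide), O=S(=O)(N(c1ccccc1)S(=O)(=O)C(F)(F)F)C(F)(F)F
Why: DBU induces E1cB loss of isopropyl isocyanate (scavenged by diethylamine) and the phenoxide is triflated in the same flask, so the protodesilylation-prone ortho-silyl phenol is never isolated.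

Step 4
Reactants: 9 (R)-4-benzyl-3-propionyloxazolidin-2-one; 10 acetaldehyde
Product: 13 (R)-4-benzyl-3-[(2R,3S)-3-hydroxy-2-methylbutanoyl]oxazolidin-2-one, via boron enolate 11 (not isolated), via boron aldolate 12 (not isolated)
Conditions: Bu2BOTf, i-Pr2NEt, CH2Cl2, 0 °C; MeCHO, −78 to 0 °C; pH 7 buffer, MeOH, H2O2, 0 °C
Reagents that add atoms: none
Why: Evans syn aldol: the Z-boron enolate reacts through a closed Zimmerman–Traxler chair on the face away from the benzyl group, so the (R)-auxiliary sets both new centres as (2R,3S).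

Step 5
Reactants: 13 (R)-4-benzyl-3-[(2R,3S)-3-hydroxy-2-methylbutanoyl]oxazolidin-2-one
Product: 14 methyl (2R,3S)-3-hydroxy-2-methylbutanoate
Conditions: MeOMgBr (MeMgBr + MeOH), MeOH/CH2Cl2, 0 °C; aq. NH4Cl
Reagents that add atoms: bromomagnesium methoxide, CO[Mg]Br
Why: Transesterification at the exocyclic imide carbonyl by the weakly basic magnesium methoxide releases the auxiliary without retro-aldol or epimerisation of the aldol.

Step 6
Reactants: 14 methyl (2R,3S)-3-hydroxy-2-methylbutanoate
Product: 15 methyl (2R,3S)-2-methyl-3-(trimethylsilyloxy)butanoate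
Conditions: TMSCl, imidazole, CH2Cl2, 0 °C; distillation
Reagents that add atoms: chlorotrimethylsilane, C[Si](C)(C)Cl
Why: Routine O-silylation of a secondary alcohol; the trimethylsilyl ether removes the O–H proton from the key step and serves as the fluoride-labile trigger.

Step 7
Reactants: 8 3,5-dimethoxy-2-(trimethylsilyl)phenyl trifluoromethanesulfonate; 15 methyl (2R,3S)-2-methyl-3-(trimethylsilyloxy)butanoate
Product: 19 (2S,3R)-5,7-dimethoxy-2,3-dimethylchroman-4-one, via 3,5-dimethoxybenzyne 16 (not isolated), via cesium alkoxide 17 (not isolated), via aryl anion 18 (not isolated)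
Conditions: CsF (slightly less than 8), 18-crown-6, THF, 0 °C to rt, 8 in excess over 15; pH 7 buffer quench at 0 °C
Reagents that add atoms: none
Why: Proposed new method: fluoride removes the aryl silicon of 8 to give aryne 16 and the oxygen-bound silicon of 15 to give alkoxide 17; the alkoxide adds to the aryne carbon remote from the flanking methoxy group (future C8a), and the aryl anion 18 so formed at C4a attacks the ester carbonyl and expels methoxide, which is silylated again by 15 or by 8 (each event feeding the next alkoxide or aryne), so that one fluoride per product suffices and the medium ends base-free. The closest known reaction types are the fluoride-mediated annulation of arynes with methyl salicylates to xanthones and the insertion of arynes into the C–O bond of carboxylic acids; a purely aliphatic β-silyloxy ester as the O/acyl donor is the unproven element. Ring B closes in the 6-exo-trig mode (addition–elimination at the ester carbon, C4a–C4) after the intermolecular O1–C8a bond has formed. No stereocentre is created; C2 and C3 are carried over from 15 with retention because no bond at either carbon is made or broken, so the syn aldol maps onto the cis-2,3-dimethyl pair. The step needs regioselective alkoxide addition, which the inductively withdrawing C5 methoxy group secures by polarising the aryne and stabilising the neighbouring C4a anion, and it needs acyl capture to outrun protonation, retro-aldol cleavage and C3 epimerisation, which is secured by the silyl ether (no O–H acid present), by a solvent without acidic C–H bonds, and by keeping fluoride below the amount of 8 so that neither alkoxide nor methoxide can accumulate.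

Step 8
Reactants: 19 (2S,3R)-5,7-dimethoxy-2,3-dimethylchroman-4-one
Product: 20 (2S,3R)-5-hydroxy-7-methoxy-2,3-dimethylchroman-4-one
Conditions: BCl3, CH2Cl2, −78 to 0 °C; ice-water
Reagents that add atoms: none
Why: Chelation-controlled ether cleavage: BCl3 bridges the C4 carbonyl and the peri C5 methoxy oxygen, so chloride demethylates only that ether under non-basic conditions that leave C2/C3 untouched.

Step 9
Reactants: 20 (2S,3R)-5-hydroxy-7-methoxy-2,3-dimethylchroman-4-one; 21 3-methylbut-2-en-1-ol
Product: 22 (2S,3R)-7-methoxy-2,3-dimethyl-5-[(3-methylbut-2-en-1-yl)oxy]chroman-4-one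
Conditions: PPh3, DIAD, THF, 0 °C to rt
Reagents that add atoms: none
Why: Mitsunobu etherification alkylates the hydrogen-bonded C5 phenol under essentially neutral conditions, avoiding the carbonate bases that would endanger the cis C2/C3 pair.

Step 10
Reactants: 22 (2S,3R)-7-methoxy-2,3-dimethyl-5-[(3-methylbut-2-en-1-yl)oxy]chroman-4-one
Product: 25 (2S,3R)-5-hydroxy-7-methoxy-2,3-dimethyl-8-(3-methylbut-2-en-1-yl)chroman-4-one, via ortho-dienone 23 (not isolated), via para-dienone 24 (not isolated)
Conditions: Eu(fod)3 (10 mol%), CHCl3, 60 °C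
Reagents that add atoms: none
Why: Lewis-acid-promoted aromatic Claisen rearrangement to C6 followed by Cope rearrangement of the dienone carries the allyl unit to C8 (para to O5) with normal prenyl connectivity, and tautomerisation restores the chelated phenol.

Step 11
Reactants: 25 (2S,3R)-5-hydroxy-7-methoxy-2,3-dimethyl-8-(3-methylbut-2-en-1-yl)chroman-4-one; 26 hexanal; 27 p-toluenesulfinic acid
Product: 28 (2S,3R)-5-hydroxy-7-methoxy-2,3-dimethyl-8-(3-methylbut-2-en-1-yl)-6-[1-(4-methylphenylsulfonyl)hexyl]chroman-4-one (both epimers at the sulfonyl-bearing carbon)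
Conditions: hexanal, p-TolSO2H, MgSO4, CH2Cl2, rt
Reagents that add atoms: none
Why: Acid-mediated three-component hydroxyalkylation–sulfination (Mannich-type condensation): C6, the only free ring A position and ortho to O5–H, attacks protonated hexanal and sulfinate traps the benzylic cation, giving a storable quinone-methide precursor.

Step 12
Reactants: 28 the C6 (1-tosylhexyl) chromanone; 29 Meldrum's acid (2,2-dimethyl-1,3-dioxane-4,6-dione)
Product: 32 O5 lactone of the target: (R)-4-pentyl-3,4-dihydropyran-2-one ring fused across O5/C5–C6 of the (2S,3R)-7-methoxy-2,3-dimethyl-8-prenylchroman-4-one core, via quinone methide 30 (not isolated), via Meldrum adduct 31 (not isolated)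
Conditions: quinidine- or quinine-derived 3,5-bis(trifluoromethyl)phenyl squaramide (10 mol%, the pseudoenantiomer that furnishes the R side-chain centre), aq. NaHCO3/CH2Cl2, rt; then PPTS (cat.), toluene, 90 °C
Reagents that add atoms: none
Why: Base-induced 1,4-elimination of sulfinate gives ortho-quinone methide 30, Meldrum's acid adds in a Michael reaction inside the hydrogen-bonded pocket of the bifunctional squaramide, which alone fixes the attacked face (catalyst control gives the R centre, the remote ring centres having no influence), and heating closes the lactone with loss of acetone and CO2.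

Step 13
Reactants: 32 O5 lactone of the target
Product: 33 (3R)-3-[(2S,3R)-5-hydroxy-7-methoxy-2,3-dimethyl-8-(3-methylbut-2-en-1-yl)-4-oxochroman-6-yl]octanoic acid
Conditions: LiOH, THF/H2O, 0 °C, short contact; 1 M HCl to pH 4 at 0 °C
Reagents that add atoms: lithium hydroxide, [Li+].[OH-]
Why: Saponification of the phenolic lactone (an aryl ester) is fast at 0 °C, so brief hydroxide exposure and cold mild acidification should free the acid before C3 can epimerise or the lactone re-form, the benzylic centre not being involved.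

Compound list
1 | 3,5-dimethoxyphenol | COc1cc(O)cc(OC)c1 | starting material
2 | 3,5-dimethoxyphenyl N-isopropylcarbamate | COc1cc(OC)cc(OC(=O)NC(C)C)c1 | intermediate
3 | 3,5-dimethoxyphenyl N-(tert-butyldimethylsilyl)-N-isopropylcarbamate | COc1cc(OC)cc(OC(=O)N(C(C)C)[Si](C)(C)C(C)(C)C)c1 | intermediate
4 | 2-lithio derivative of 3 | COc1cc(OC)c([Li])c(OC(=O)N(C(C)C)[Si](C)(C)C(C)(C)C)c1 | intermediate
5 | 3,5-dimethoxy-2-(trimethylsilyl)phenyl N-(tert-butyldimethylsilyl)-N-isopropylcarbamate | COc1cc(OC)c([Si](C)(C)C)c(OC(=O)N(C(C)C)[Si](C)(C)C(C)(C)C)c1 | intermediate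
6 | 3,5-dimethoxy-2-(trimethylsilyl)phenyl N-isopropylcarbamate | COc1cc(OC)c([Si](C)(C)C)c(OC(=O)NC(C)C)c1 | intermediate
7 | 3,5-dimethoxy-2-(trimethylsilyl)phenol | COc1cc(OC)c([Si](C)(C)C)c(O)c1 | intermediate
8 | 3,5-dimethoxy-2-(trimethylsilyl)phenyl trifluoromethanesulfonate | COc1cc(OC)c([Si](C)(C)C)c(OS(=O)(=O)C(F)(F)F)c1 | intermediate
9 | (R)-4-benzyl-3-propionyloxazolidin-2-one | CCC(=O)N1[C@H](Cc2ccccc2)COC1=O | starting material
10 | acetaldehyde | CC=O | starting material
11 | (Z)-dibutylboron enolate of 9 | C/C=C(\OB(CCCC)CCCC)N1[C@H](Cc2ccccc2)COC1=O | intermediate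
12 | O-dibutylboryl aldolate of 13 | CCCCB(CCCC)O[C@@H](C)[C@@H](C)C(=O)N1[C@H](Cc2ccccc2)COC1=O | intermediate
13 | (R)-4-benzyl-3-[(2R,3S)-3-hydroxy-2-methylbutanoyl]oxazolidin-2-one | O[C@@H](C)[C@@H](C)C(=O)N1[C@H](Cc2ccccc2)COC1=O | intermediate
14 | methyl (2R,3S)-3-hydroxy-2-methylbutanoate | O[C@@H](C)[C@@H](C)C(=O)OC | intermediate
15 | methyl (2R,3S)-2-methyl-3-(trimethylsilyloxy)butanoate | C[Si](C)(C)O[C@@H](C)[C@@H](C)C(=O)OC | intermediate
16 | 3,5-dimethoxybenzyne | COC1=CC(OC)=CC#C1 | intermediate
17 | cesium alkoxide of 14 | [Cs+].[O-][C@@H](C)[C@@H](C)C(=O)OC | intermediate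
18 | cesium salt of methyl (2R,3S)-3-(3,5-dimethoxyphenoxy)-2-methylbutanoate metalated at the ring carbon between the two oxygen-bearing carbons | [Cs+].COc1cc(OC)[c-]c(O[C@@H](C)[C@@H](C)C(=O)OC)c1 | intermediate
19 | (2S,3R)-5,7-dimethoxy-2,3-dimethylchroman-4-one | COc1cc(OC)c2c(c1)O[C@@H](C)[C@@H](C)C2=O | intermediate
20 | (2S,3R)-5-hydroxy-7-methoxy-2,3-dimethylchroman-4-one | COc1cc(O)c2c(c1)O[C@@H](C)[C@@H](C)C2=O | intermediate
21 | 3-methylbut-2-en-1-ol | CC(C)=CCO | starting material
22 | (2S,3R)-7-methoxy-2,3-dimethyl-5-[(3-methylbut-2-en-1-yl)oxy]chroman-4-one | COc1cc(OCC=C(C)C)c2c(c1)O[C@@H](C)[C@@H](C)C2=O | intermediate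
23 | ortho-dienone: (2S,3R)-7-methoxy-2,3-dimethyl-6-(2-methylbut-3-en-2-yl)-2,3-dihydro-6H-chromene-4,5-dione | C=CC(C)(C)C1C(=O)C2=C(C=C1OC)O[C@@H](C)[C@@H](C)C2=O | intermediate
24 | para-dienone: (2S,3R)-7-methoxy-2,3-dimethyl-8-(3-methylbut-2-en-1-yl)-2,3-dihydro-8H-chromene-4,5-dione | COC1=CC(=O)C2=C(C1CC=C(C)C)O[C@@H](C)[C@@H](C)C2=O | intermediate
25 | (2S,3R)-5-hydroxy-7-methoxy-2,3-dimethyl-8-(3-methylbut-2-en-1-yl)chroman-4-one | COc1cc(O)c2c(c1CC=C(C)C)O[C@@H](C)[C@@H](C)C2=O | intermediate
26 | hexanal | CCCCCC=O | starting material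
27 | p-toluenesulfinic acid | Cc1ccc(S(=O)O)cc1 | starting material
28 | (2S,3R)-5-hydroxy-7-methoxy-2,3-dimethyl-8-(3-methylbut-2-en-1-yl)-6-[1-(4-methylphenylsulfonyl)hexyl]chroman-4-one | CCCCCC(c1c(O)c2c(c(CC=C(C)C)c1OC)O[C@@H](C)[C@@H](C)C2=O)S(=O)(=O)c1ccc(C)cc1 | intermediate
29 | Meldrum's acid | CC1(C)OC(=O)CC(=O)O1 | starting material
30 | ortho-quinone methide: 6-hexylidene-7-methoxy-2,3-dimethyl-8-prenyl-2,3-dihydrochromene-4,5-dione, (2S,3R) | CCCCCC=C1C(=O)C2=C(O[C@@H](C)[C@@H](C)C2=O)C(CC=C(C)C)=C1OC | intermediate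
31 | 5-[(1R)-1-(chromanon-6-yl)hexyl] Meldrum's acid adduct | CCCCC[C@H](C1C(=O)OC(C)(C)OC1=O)c1c(O)c2c(c(CC=C(C)C)c1OC)O[C@@H](C)[C@@H](C)C2=O | intermediate
32 | O5 lactone of 33 ((R)-4-pentyl-3,4-dihydropyran-2-one fused at C5–C6) | CCCCC[C@H](CC(=O)O3)c1c3c2c(c(CC=C(C)C)c1OC)O[C@@H](C)[C@@H](C)C2=O | intermediate
33 | (3R)-3-[(2S,3R)-5-hydroxy-7-methoxy-2,3-dimethyl-8-(3-methylbut-2-en-1-yl)-4-oxochroman-6-yl]octanoic acid | CCCCC[C@H](CC(=O)O)c1c(O)c2c(c(CC=C(C)C)c1OC)O[C@@H](C)[C@@H](C)C2=O | target

Total step count: 13. Longest linear sequence: 10 steps (1–3, then 7–13; the ester branch 4–6 is equally long up to step 7).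

Steps most likely to fail

Step 7 (the step beyond known chemistry). The C4a anion may be protonated before it reaches the ester, the transient alkoxide may fragment by retro-aldol, or C3 may epimerise in the basic medium. The fallback uses known chemistry and forms O1–C2 by SN2 displacement instead of O1–C8a; it sets out from 1 and returns at 19. Phenol 1 is protected (MOMCl, i-Pr2NEt) as 1,3-dimethoxy-5-(methoxymethoxy)benzene F1. Commercial methyl (R)-3-hydroxybutanoate is methylated by the Fráter–Seebach dianion protocol (LDA, MeI) to the anti ester methyl (2R,3R)-3-hydroxy-2-methylbutanoate F2. Silylation (TBSCl, imidazole) gives methyl (2R,3R)-3-(tert-butyldimethylsilyloxy)-2-methylbutanoate F3, and amidation (MeNHOMe·HCl, i-PrMgCl) gives the Weinreb amide (2R,3R)-3-(tert-butyldimethylsilyloxy)-N-methoxy-N,2-dimethylbutanamide F4. Lithiation of F1 between the two oxygen groups (n-BuLi, THF) and acylation with F4 gives (2R,3R)-3-(tert-butyldimethylsilyloxy)-1-[2,4-dimethoxy-6-(methoxymethoxy)phenyl]-2-methylbutan-1-one F5. HCl in methanol removes both protecting groups to give (2R,3R)-3-hydroxy-1-(2-hydroxy-4,6-dimethoxyphenyl)-2-methylbutan-1-one F6. Mitsunobu cyclisation (PPh3, DIAD) closes ring B with inversion at the carbinol carbon, which converts the anti aldol into the cis chromanone 19.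

Step 12. Facial discrimination at the quinone methide may be insufficient, or the alkyl-substituted quinone methide may tautomerise to a styrene before the Michael addition. The fallback makes ring A the nucleophile toward a chiral iminium ion; it sets out from 25 and returns at 32. Phenol 25 is treated with (E)-oct-2-enal, diphenylprolinol trimethylsilyl ether (enantiomer chosen for the R centre) and benzoic acid. Friedel–Crafts alkylation at C6 and closure of the aldehyde onto O5 should give the lactol (R)-2-hydroxy-4-pentyl-3,4-dihydro-2H-pyran fused at C5–C6 of the chromanone F7. Oxidation (PhI(OAc)2, TEMPO cat.) then gives lactone 32.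

Step 11. C6 hydroxyalkylation of the hydrogen-bonded acyl phenol may be sluggish, or the acid may attack the prenyl double bond. The fallback uses a far stronger preformed electrophile without Brønsted acid and gives up catalyst control; it sets out from 25 and returns at 32. Knoevenagel condensation of 26 with 29 gives 5-hexylidene-2,2-dimethyl-1,3-dioxane-4,6-dione F8. Yb(OTf)3-catalysed conjugate addition of C6 of 25 and decarboxylative lactonisation (MeNO2, warm) should give 32 together with its epimer at the pentyl-bearing carbon, the (S)-lactone F9. Lactone 32 is then separated from F9 by preparative HPLC.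

Further compounds
F1 | step 7 | 1,3-dimethoxy-5-(methoxymethoxy)benzene | COCOc1cc(OC)cc(OC)c1
F2 | step 7 | methyl (2R,3R)-3-hydroxy-2-methylbutanoate | O[C@H](C)[C@@H](C)C(=O)OC
F3 | step 7 | methyl (2R,3R)-3-(tert-butyldimethylsilyloxy)-2-methylbutanoate | CC(C)(C)[Si](C)(C)O[C@H](C)[C@@H](C)C(=O)OC
F4 | step 7 | (2R,3R)-3-(tert-butyldimethylsilyloxy)-N-methoxy-N,2-dimethylbutanamide | CC(C)(C)[Si](C)(C)O[C@H](C)[C@@H](C)C(=O)N(C)OC
F5 | step 7 | (2R,3R)-3-(tert-butyldimethylsilyloxy)-1-[2,4-dimethoxy-6-(methoxymethoxy)phenyl]-2-methylbutan-1-one | CC(C)(C)[Si](C)(C)O[C@H](C)[C@@H](C)C(=O)c1c(OC)cc(OC)cc1OCOC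
F6 | step 7 | (2R,3R)-3-hydroxy-1-(2-hydroxy-4,6-dimethoxyphenyl)-2-methylbutan-1-one | O[C@H](C)[C@@H](C)C(=O)c1c(O)cc(OC)cc1OC
F7 | step 12 | lactol of 32 ((R)-2-hydroxy-4-pentyl-3,4-dihydro-2H-pyran fused at C5–C6, anomers) | CCCCC[C@H](CC(O)O3)c1c3c2c(c(CC=C(C)C)c1OC)O[C@@H](C)[C@@H](C)C2=O
F8 | step 11 | 5-hexylidene-2,2-dimethyl-1,3-dioxane-4,6-dione | CCCCCC=C1C(=O)OC(C)(C)OC1=O
F9 | step 11 | epimer of 32 at the pentyl-bearing carbon ((S)-lactone) | CCCCC[C@@H](CC(=O)O3)c1c3c2c(c(CC=C(C)C)c1OC)O[C@@H](C)[C@@H](C)C2=O
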